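## Retrosynthetic overview

1. Ring C of the flavanone is opened at the O1–C2 bond to a 2′,4′,6′-trihydroxychalcone; the forward step is a catalyst-controlled intramolecular oxa-Michael C–O closure, run last, that sets C2 and picks the phenol beside the side chain.
2. The chalcone is cut at Cα=Cβ (Claisen–Schmidt) to a fully substituted acetophenone and benzaldehyde.
3. The acetophenone is cut at the aryl–CH bond (asymmetric Friedel–Crafts-type Michael addition, sets the benzylic stereocenter) to 2,4,6-trihydroxy-3-methylacetophenone and isopentylidene-syncarpic acid.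
4. These come from methylphloroglucinol + acetyl chloride and from syncarpic acid + isovaleraldehyde.
5. Ring order: ring A, ring B and the syncarpyl ring are bought; only the pyranone ring C is built, in the final step.

Assumption: syncarpic acid is taken as a catalogue compound (otherwise its two-step preparation from 2,4,6-trihydroxyacetophenone precedes step 2), and the target is read from the SMILES as (2R) at the flavanone carbon and (S) at the benzylic carbon.

Notation: "syncarpyl" = 2-hydroxy-3,3,5,5-tetramethyl-4,6-dioxocyclohex-1-en-1-yl (the enol of syncarpic acid, bonded through C1 of that ring).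

## Route

Step 1
Reactants: 1 2-methylbenzene-1,3,5-triol (2,4,6-trihydroxytoluene); 2 acetyl chloride
Product: 3 1-(2,4,6-trihydroxy-3-methylphenyl)ethan-1-one
Conditions: AlCl3 (3.5 equiv), PhNO2–CH2Cl2, 0 → 60 °C, 3 h; ice/2 M HCl
Reagents that add atoms: none
Why: Friedel–Crafts acylation of a phloroglucinol, where the two free ring positions of 1 are equivalent and the first acyl group deactivates the ring against a second one, so mono-C-acetylation results (no stereocenter).

Step 2
Reactants: 4 syncarpic acid (2,2,4,4-tetramethylcyclohexane-1,3,5-trione); 5 3-methylbutanal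
Product: 7 2,2,4,4-tetramethyl-6-(3-methylbutylidene)cyclohexane-1,3,5-trione, via piperidine Mannich base 6 (not isolated)
Conditions: piperidine (1.1 equiv), CH2Cl2, 0 °C → rt, 1 h; then 1 M HCl (aq), 0 °C; dried CH2Cl2 solution used at once
Reagents that add atoms: none
Why: Knoevenagel condensation run through the amine adduct, which stops a second syncarpic acid from adding to the alkylidene, followed by acid-triggered β-elimination of piperidine to the symmetric alkylidene trione (no stereocenter, no E/Z issue).

Step 3
Reactants: 3 1-(2,4,6-trihydroxy-3-methylphenyl)ethan-1-one; 7 2,2,4,4-tetramethyl-6-(3-methylbutylidene)cyclohexane-1,3,5-trione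
Product: 8 1-{2,4,6-trihydroxy-3-methyl-5-[(1S)-3-methyl-1-syncarpylbutyl]phenyl}ethan-1-one
Conditions: 7 (1.2 equiv), epi-quinine- or epi-quinidine-derived N-[3,5-bis(trifluoromethyl)phenyl]thiourea (20 mol%, of the sense that gives the (S) adduct), CH2Cl2–THF (5:1), −30 °C, 48 h
Reagents that add atoms: none
Why: Catalytic asymmetric Friedel–Crafts-type Michael addition, a known reaction class for acylphloroglucinols and alkylidene syncarpic acids, in which the only free aryl carbon of 3 attacks the thiourea-bound alkylidene from the quinuclidinium-paired phenolate and the catalyst pocket sets the (S) benzylic center (sense to be confirmed on the first run by ECD or X-ray).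

Step 4
Reactants: 8 1-{2,4,6-trihydroxy-3-methyl-5-[(1S)-3-methyl-1-syncarpylbutyl]phenyl}ethan-1-one; 9 benzaldehyde
Product: 11 (2E)-3-phenyl-1-{2,4,6-trihydroxy-3-methyl-5-[(1S)-3-methyl-1-syncarpylbutyl]phenyl}prop-2-en-1-one, via aldol adduct 10 (not isolated)
Conditions: 9 (3 equiv), KOH (50% aq, 15 equiv), EtOH, Ar, 0 °C → rt, 36 h; poured into ice/2 M HCl (pH 2), cold extraction
Reagents that add atoms: none
Why: Claisen–Schmidt condensation (aldol addition, then E1cB dehydration) with non-enolisable benzaldehyde gives the (E)-enone, the chalcone stays ring-open as its phenolate in strong base, and the benzylic center is not acidic because the syncarpyl unit is already an enolate, so no new stereocenter is made and the existing one is kept.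

Step 5
Reactants: 11 (2E)-3-phenyl-1-{2,4,6-trihydroxy-3-methyl-5-[(1S)-3-methyl-1-syncarpylbutyl]phenyl}prop-2-en-1-one
Product: 12 (2R)-5,7-dihydroxy-6-methyl-8-[(1S)-3-methyl-1-syncarpylbutyl]-2-phenyl-2,3-dihydro-4H-chromen-4-one
Conditions: epi-quinine- or epi-quinidine-derived N-[3,5-bis(trifluoromethyl)phenyl]squaramide (10 mol%, pseudo-enantiomer as required for the (2R) flavanone), PhMe–CH2Cl2 (3:1), 0.02 M, −30 °C, 24–48 h; cold SiO2 plug (EtOAc + 1% AcOH)
Reagents that add atoms: none
Why: Proposed new method: a substrate-anchored, site- and face-selective intramolecular oxa-Michael addition in which the syncarpyl vinylogous acid of 11 (pKa about 5, well below the phenols) protonates the catalyst quinuclidine so that a contact ion pair holds the chiral ammonium at the side chain next to 6′-OH, the syncarpyl enolate oxygen serves as internal general base for 6′-OH while 2′-OH keeps its chelate to the enone C=O and thereby turns Cβ towards O-6′, and the squaramide N–H pair binds that carbonyl and leaves the Re face of Cβ open, so the O1–C2 bond forms from the phenol beside the side chain with (2R) configuration before the quinuclidinium protonates the enolate carbon; the closest known reaction type is the bifunctional cinchona-thiourea-catalysed intramolecular oxa-Michael cyclisation of ester-activated 2′-hydroxy enones to flavanones (and the general-base cyclisation by chalcone isomerase), which has not been shown for unactivated 2′,6′-dihydroxychalcones, for choosing between two ortho phenols, or with a substrate-borne acid as the catalyst anchor.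

## Compound list

1 | 2-methylbenzene-1,3,5-triol (2,4,6-trihydroxytoluene) | Cc1c(O)cc(O)cc1O | starting material
2 | acetyl chloride | CC(=O)Cl | starting material
3 | 1-(2,4,6-trihydroxy-3-methylphenyl)ethan-1-one | CC(=O)c1c(O)cc(O)c(C)c1O | intermediate
4 | syncarpic acid (2,2,4,4-tetramethylcyclohexane-1,3,5-trione; exists largely as its enol) | CC1(C)C(=O)CC(=O)C(C)(C)C1=O | starting material
5 | 3-methylbutanal (isovaleraldehyde) | CC(C)CC=O | starting material
6 | 5-hydroxy-2,2,6,6-tetramethyl-4-[3-methyl-1-(piperidin-1-yl)butyl]cyclohex-4-ene-1,3-dione (racemic Mannich base) | CC(C)CC(N1CCCCC1)C1=C(O)C(C)(C)C(=O)C(C)(C)C1=O | intermediate (not isolated)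
7 | 2,2,4,4-tetramethyl-6-(3-methylbutylidene)cyclohexane-1,3,5-trione | CC(C)CC=C1C(=O)C(C)(C)C(=O)C(C)(C)C1=O | intermediate
8 | 1-{2,4,6-trihydroxy-3-methyl-5-[(1S)-3-methyl-1-syncarpylbutyl]phenyl}ethan-1-one | CC(=O)c1c(O)c(C)c(O)c([C@H](CC(C)C)C2=C(O)C(C)(C)C(=O)C(C)(C)C2=O)c1O | intermediate
9 | benzaldehyde | O=Cc1ccccc1 | starting material
10 | 3-hydroxy-3-phenyl-1-{2,4,6-trihydroxy-3-methyl-5-[(1S)-3-methyl-1-syncarpylbutyl]phenyl}propan-1-one (both carbinol epimers) | O=C(CC(O)c1ccccc1)c1c(O)c(C)c(O)c([C@H](CC(C)C)C2=C(O)C(C)(C)C(=O)C(C)(C)C2=O)c1O | intermediate (not isolated)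
11 | (2E)-3-phenyl-1-{2,4,6-trihydroxy-3-methyl-5-[(1S)-3-methyl-1-syncarpylbutyl]phenyl}prop-2-en-1-one | O=C(/C=C/c1ccccc1)c1c(O)c(C)c(O)c([C@H](CC(C)C)C2=C(O)C(C)(C)C(=O)C(C)(C)C2=O)c1O | intermediate
12 | (2R)-5,7-dihydroxy-6-methyl-8-[(1S)-3-methyl-1-syncarpylbutyl]-2-phenyl-2,3-dihydro-4H-chromen-4-one | Cc1c(O)c2c(c([C@H](CC(C)C)C3=C(O)C(C)(C)C(=O)C(C)(C)C3=O)c1O)O[C@@H](c1ccccc1)CC2=O | target

## Count and risks

Total steps: 5. Longest linear sequence: 4 (steps 1, 3, 4, 5 from compound 1); step 2 is a one-step side branch.

**Step 3 (asymmetric Michael addition).** The product is a vinylogous acid that titrates the amine catalyst, selectivities in this reaction class are often moderate, and the alkylidene can deconjugate under base. The fallback sets out from 3 and 7 and gives up catalyst control. NaH (2.2 equiv) in THF at 0 °C → rt gives the racemic adduct, that is 8 together with its enantiomer 1-{2,4,6-trihydroxy-3-methyl-5-[(1R)-3-methyl-1-syncarpylbutyl]phenyl}ethan-1-one F1. The racemate is resolved by preparative chiral SFC (polysaccharide phase, CO2/MeOH with 0.1% HCO2H), and the route is rejoined at 8.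

**Step 4 (Claisen–Schmidt on the polyanion of 8).** The tetra-anion is a sluggish ketone enolate precursor, long exposure to KOH could erode the benzylic center by retro-Michael loss of syncarpate, and the product can cyclise without control if the quench passes slowly through neutral pH. The fallback reverses the order of the two C–C bond formations and sets out from 3. Condensation of 3 with 9 (KOH, EtOH–H2O, rt) runs through the aldol adduct 3-hydroxy-3-phenyl-1-(2,4,6-trihydroxy-3-methylphenyl)propan-1-one F2 to the simple chalcone (2E)-3-phenyl-1-(2,4,6-trihydroxy-3-methylphenyl)prop-2-en-1-one F3. The polyanion of F3 (NaH, 3.3 equiv, THF, 0 °C; the chalcone stays ring-open in strong base) is then added to 7. This gives racemic material, that is 11 together with its enantiomer (2E)-3-phenyl-1-{2,4,6-trihydroxy-3-methyl-5-[(1R)-3-methyl-1-syncarpylbutyl]phenyl}prop-2-en-1-one F4. Preparative chiral SFC brings the route back at 11.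

**Step 5 (the proposed oxa-Michael closure).** Three things are unproven:
- whether the ion-pair anchor really directs the closure to 6′-OH and not to the less hindered 2′-OH;
- the sense and level of face selection, including a possible mismatch with the (S) side-chain center (both pseudo-enantiomeric squaramides to be tried);
- whether the product epimerises by retro-oxa-Michael before the catalyst is removed.

The fallback uses known chemistry and sets out from 11. NaOAc (3 equiv) in EtOH at 60 °C cyclises the chalcone without control to a mixture of four flavanones: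
- the target 12;
- its C2 epimer (2S)-5,7-dihydroxy-6-methyl-8-[(1S)-3-methyl-1-syncarpylbutyl]-2-phenyl-2,3-dihydro-4H-chromen-4-one F5;
- the regioisomer (2R)-5,7-dihydroxy-8-methyl-6-[(1S)-3-methyl-1-syncarpylbutyl]-2-phenyl-2,3-dihydro-4H-chromen-4-one F6;
- the regioisomer (2S)-5,7-dihydroxy-8-methyl-6-[(1S)-3-methyl-1-syncarpylbutyl]-2-phenyl-2,3-dihydro-4H-chromen-4-one F7.

All four are diastereomers or constitutional isomers, so preparative reversed-phase HPLC separates them, and the route is rejoined at 12. The three unwanted isomers can be reopened to 11 with KOH/EtOH and cycled again.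

## Further compounds

F1 | step 3 | 1-{2,4,6-trihydroxy-3-methyl-5-[(1R)-3-methyl-1-syncarpylbutyl]phenyl}ethan-1-one | CC(=O)c1c(O)c(C)c(O)c([C@@H](CC(C)C)C2=C(O)C(C)(C)C(=O)C(C)(C)C2=O)c1O
F2 | step 4 | 3-hydroxy-3-phenyl-1-(2,4,6-trihydroxy-3-methylphenyl)propan-1-one (racemic) | O=C(CC(O)c1ccccc1)c1c(O)cc(O)c(C)c1O
F3 | step 4 | (2E)-3-phenyl-1-(2,4,6-trihydroxy-3-methylphenyl)prop-2-en-1-one | O=C(/C=C/c1ccccc1)c1c(O)cc(O)c(C)c1O
F4 | step 4 | (2E)-3-phenyl-1-{2,4,6-trihydroxy-3-methyl-5-[(1R)-3-methyl-1-syncarpylbutyl]phenyl}prop-2-en-1-one | O=C(/C=C/c1ccccc1)c1c(O)c(C)c(O)c([C@@H](CC(C)C)C2=C(O)C(C)(C)C(=O)C(C)(C)C2=O)c1O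
F5 | step 5 | (2S)-5,7-dihydroxy-6-methyl-8-[(1S)-3-methyl-1-syncarpylbutyl]-2-phenyl-2,3-dihydro-4H-chromen-4-one | Cc1c(O)c2c(c([C@H](CC(C)C)C3=C(O)C(C)(C)C(=O)C(C)(C)C3=O)c1O)O[C@H](c1ccccc1)CC2=O
F6 | step 5 | (2R)-5,7-dihydroxy-8-methyl-6-[(1S)-3-methyl-1-syncarpylbutyl]-2-phenyl-2,3-dihydro-4H-chromen-4-one | Cc1c(O)c([C@H](CC(C)C)C3=C(O)C(C)(C)C(=O)C(C)(C)C3=O)c(O)c2c1O[C@@H](c1ccccc1)CC2=O
F7 | step 5 | (2S)-5,7-dihydroxy-8-methyl-6-[(1S)-3-methyl-1-syncarpylbutyl]-2-phenyl-2,3-dihydro-4H-chromen-4-one | Cc1c(O)c([C@H](CC(C)C)C3=C(O)C(C)(C)C(=O)C(C)(C)C3=O)c(O)c2c1O[C@H](c1ccccc1)CC2=O
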